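1. Hardest feature: the lone (R)-centre C1' of the cyclohexene ring. It is a tertiary allylic CH wedged between quaternary C6'(CH3)2 and the olefin C2'(CH3)=C3'H (the less stable α-position). It lies far from any heteroatom and carries the long (E,E)-chain (Cα, Cβ = first two chain CH2).
2. Enabling feature: C1'–C2'(CH3)=C3' is an allyl triad. The bond C1'–Cα plus the olefin C2'=C3' is therefore the [3,3] image of a C3'–O ester bond plus an olefin C1'=C2', that is, of an ester of flat, enone-derived 2,4,4-trimethylcyclohex-2-enol.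
3. Cuts: quinone to 1,4-dimethoxyarene; Cα–H to Cα–CO2H; C1'–Cα to C3'–O–C(=O)–Cα (retro-Ireland–Claisen); Cα–Cβ to acetate enolate plus allylic bromide; aryl–CH2 to aryllithium plus geranyl bromide.
4. Forward: the one ring to be built (C4 + C5 annulation to the cyclohexenone) comes first. The chain is then joined in the order aryl + geranyl, terminal CH3 to CH2Br, Cα–Cβ by alkylation of the chiral acetate, C1'–Cα by the ester-tethered shift, loss of CO2, release of the quinone.
5. Stereochemistry: a CBS reduction sets (S)-C3'–O and the suprafacial shift turns it into (R)-C1'. Both Cα epimers converge when CO2 leaves. One (E)-olefin is bought with geranyl bromide; the other is fixed by the (E)-selective SeO2 oxidation.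

Key step: step 8

Remark: the centre written [C@H] in the SMILES is read as (R), the spatial sense of (R)-α-ionone (CIP order C2' > C6' > chain > H); the primed ring locants of the target are also used for its precursors.

Step 1
Reactants: 1 isobutyraldehyde; 2 ethyl vinyl ketone
Product: 4 2,4,4-trimethylcyclohex-2-en-1-one, via 2,2-dimethyl-5-oxoheptanal 3 (not isolated)
Conditions: conc. H2SO4 (cat.), PhMe, 45 °C, then reflux (Dean–Stark)
Reagents that add atoms: none
Why: Acid-catalysed Michael addition of the aldehyde enol to the vinyl ketone gives 3, whose only possible six-membered aldol condensation (ethyl-side α-CH2 onto CHO) closes the ring in a Robinson-type annulation that forms no stereocentre.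

Step 2
Reactants: 4 2,4,4-trimethylcyclohex-2-en-1-one
Product: 5 (1S)-2,4,4-trimethylcyclohex-2-en-1-ol
Conditions: (R)-Me-CBS oxazaborolidine (cat.), BH3·SMe2, THF, −20 °C; aq. work-up
Reagents that add atoms: none
Why: In the Corey–Bakshi–Shibata reduction the catalyst–borane complex binds the carbonyl oxygen anti to the larger flank, here the methyl-bearing sp2 carbon C2, so the (R)-catalyst should deliver hydride 1,2 to the face that gives the (S)-carbinol.

Step 3
Reactants: 5 (1S)-2,4,4-trimethylcyclohex-2-en-1-ol
Product: 6 (1S)-2,4,4-trimethylcyclohex-2-en-1-yl acetate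
Conditions: Ac2O, DMAP (cat.), pyridine, 0 °C → rt
Reagents that add atoms: acetic anhydride, CC(=O)OC(C)=O
Why: DMAP-catalysed O-acylation takes place at oxygen only and leaves the C–O stereocentre untouched.

Step 4
Reactants: 7 1,4-dimethoxybenzene; 8 geranyl bromide
Product: 10 2-[(2E)-3,7-dimethylocta-2,6-dien-1-yl]-1,4-dimethoxybenzene, via (2,5-dimethoxyphenyl)lithium 9 (not isolated)
Conditions: n-BuLi, TMEDA, THF, 0 °C → rt; then 8, −78 °C → rt
Reagents that add atoms: none
Why: Directed ortho-lithiation of the symmetric diether (all four ring CH are equivalent) is followed by SN2 alkylation with the primary allylic bromide, which keeps the (E)-olefin.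

Step 5
Reactants: 10 2-[(2E)-3,7-dimethylocta-2,6-dien-1-yl]-1,4-dimethoxybenzene
Product: 11 (2E,6E)-8-(2,5-dimethoxyphenyl)-2,6-dimethylocta-2,6-dien-1-ol
Conditions: SeO2 (cat.), t-BuOOH, salicylic acid (cat.), CH2Cl2, 0 °C, stopped at partial conversion (10 recycled)
Reagents that add atoms: tert-butyl hydroperoxide, CC(C)(C)OO (oxygen atom, relayed by catalytic SeO2)
Why: Allylic hydroxylation with SeO2 (ene reaction, then [2,3]-shift of the allylseleninic acid) should attack the more accessible terminal Me2C=CH unit and oxidise the methyl trans to the chain, which fixes the (E)-geometry of the second trisubstituted olefin.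

Step 6
Reactants: 11 (2E,6E)-8-(2,5-dimethoxyphenyl)-2,6-dimethylocta-2,6-dien-1-ol
Product: 12 2-[(2E,6E)-8-bromo-3,7-dimethylocta-2,6-dien-1-yl]-1,4-dimethoxybenzene
Conditions: CBr4, PPh3, CH2Cl2, 0 °C; used without storage
Reagents that add atoms: carbon tetrabromide, BrC(Br)(Br)Br
Why: In the Appel reaction bromide displaces the alkoxyphosphonium group by SN2 at the primary allylic carbon under neutral conditions, without allylic transposition or loss of olefin geometry.

Step 7
Reactants: 6 (1S)-2,4,4-trimethylcyclohex-2-en-1-yl acetate; 12 2-[(2E,6E)-8-bromo-3,7-dimethylocta-2,6-dien-1-yl]-1,4-dimethoxybenzene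
Product: 14 (1S)-2,4,4-trimethylcyclohex-2-en-1-yl (4E,8E)-10-(2,5-dimethoxyphenyl)-4,8-dimethyldeca-4,8-dienoate, via lithium enolate 13 (not isolated)
Conditions: 6 (slight excess), LDA, THF, −78 °C; then 12, DMPU, −78 → −30 °C
Reagents that add atoms: none
Why: This is an ester enolate alkylation in which the kinetic lithium enolate of a hindered secondary acetate reacts by SN2 with the reactive primary allylic bromide, DMPU favours alkylation over Claisen self-condensation, and the cold enolate neither rearranges nor touches the carbinol centre.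

Step 8
Reactants: 14 (1S)-2,4,4-trimethylcyclohex-2-en-1-yl (4E,8E)-10-(2,5-dimethoxyphenyl)-4,8-dimethyldeca-4,8-dienoate
Product: 17 (4E,8E)-10-(2,5-dimethoxyphenyl)-4,8-dimethyl-2-[(1R)-2,6,6-trimethylcyclohex-2-en-1-yl]deca-4,8-dienoic acid (C2 epimers), via silyl ketene acetal 15 (not isolated), via silyl ester 16 (not isolated)
Conditions: LDA, TBSCl, THF–DMPU, −78 °C → rt; solvent change to PhMe, 100 °C; then AcOH–THF–H2O, rt
Reagents that add atoms: none
Why: Kinetic deprotonation and O-silylation turn 14 into ketene acetal 15, whose unit Cα=C–O–C3'–C2'=C1' undergoes the Ireland–Claisen [3,3]-sigmatropic rearrangement on heating, the closest known reaction type being the same rearrangement of cyclohex-2-enyl esters, including cases that form a bond beside a quaternary carbon. No ring is closed, and the cyclic six-atom transition state (chair or boat) can exist only on the ring face that carries the C3'–O bond, so C1'–Cα forms suprafacially on that face and (S)-C3'–O is translated into (R)-C1'. The same bond shift moves the ring olefin from C1'=C2' to C2'=C3', so the less stable α-position arises under kinetic, non-acidic conditions that offer no path to the β- or γ-isomer. The selectivity needed is regiochemical, bond formation at the allyl terminus next to C6'(CH3)2 instead of the open terminus that any intermolecular allylation would choose, and the ester tether secures it because it can reach only C1'. Cα forms as a mixture of epimers whatever the ketene acetal geometry or the chair/boat preference, which is harmless because step 9 turns this carbon into a CH2. The chain olefins, the aryl ethers and the benzylic–allylic CH2 should be inert to LDA at −78 °C on the time scale of ester deprotonation, and to toluene at 100 °C.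

Step 9
Reactants: 17 (4E,8E)-10-(2,5-dimethoxyphenyl)-4,8-dimethyl-2-[(1R)-2,6,6-trimethylcyclohex-2-en-1-yl]deca-4,8-dienoic acid (C2 epimers)
Product: 19 2-{(2E,6E)-3,7-dimethyl-9-[(1R)-2,6,6-trimethylcyclohex-2-en-1-yl]nona-2,6-dien-1-yl}-1,4-dimethoxybenzene, via Barton ester 18 (not isolated)
Conditions: 1-hydroxypyridine-2(1H)-thione, DCC, DMAP (cat.), CH2Cl2, 0 °C → rt, dark; then Bu3SnH, PhMe, hν (W lamp), rt
Reagents that add atoms: none
Why: In the Barton reductive decarboxylation, thiohydroxamate 18 fragments in a radical chain to CO2 and the planar secondary Cα radical (so both epimers of 17 give the same CH2), and Bu3SnH should trap this radical faster than the slow, reversible 3-exo closures onto the two homoallylic olefins, a stannane being preferred to a thiol because thiyl radicals add reversibly to trisubstituted olefins and could erode the (E)-geometry.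

Step 10
Reactants: 19 2-{(2E,6E)-3,7-dimethyl-9-[(1R)-2,6,6-trimethylcyclohex-2-en-1-yl]nona-2,6-dien-1-yl}-1,4-dimethoxybenzene
Product: 20 2-{(2E,6E)-3,7-dimethyl-9-[(1R)-2,6,6-trimethylcyclohex-2-en-1-yl]nona-2,6-dien-1-yl}cyclohexa-2,5-diene-1,4-dione (target)
Conditions: (NH4)2Ce(NO3)6, MeCN–H2O, 0 °C, short contact time
Reagents that add atoms: water, O
Why: Cerium(IV) oxidative demethylation of a 1,4-dimethoxyarene (two one-electron oxidations, water attacking the ipso carbons, methanol leaving) is the standard release of prenylated benzoquinones and is fast enough at 0 °C to spare the isolated trisubstituted olefins and the remote C1' centre.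

Compound list
1 | isobutyraldehyde (2-methylpropanal) | CC(C)C=O | starting material
2 | ethyl vinyl ketone (pent-1-en-3-one) | CCC(=O)C=C | starting material
3 | 2,2-dimethyl-5-oxoheptanal | CCC(=O)CCC(C)(C)C=O | intermediate
4 | 2,4,4-trimethylcyclohex-2-en-1-one | CC1=CC(C)(C)CCC1=O | intermediate
5 | (1S)-2,4,4-trimethylcyclohex-2-en-1-ol | CC1=CC(C)(C)CC[C@@H]1O | intermediate
6 | (1S)-2,4,4-trimethylcyclohex-2-en-1-yl acetate | CC1=CC(C)(C)CC[C@@H]1OC(C)=O | intermediate
7 | 1,4-dimethoxybenzene | COc1ccc(OC)cc1 | starting material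
8 | geranyl bromide [(2E)-1-bromo-3,7-dimethylocta-2,6-diene] | CC(C)=CCC/C(C)=C/CBr | starting material
9 | (2,5-dimethoxyphenyl)lithium | [Li]c1cc(OC)ccc1OC | intermediate
10 | 2-[(2E)-3,7-dimethylocta-2,6-dien-1-yl]-1,4-dimethoxybenzene | CC(C)=CCC/C(C)=C/Cc1cc(OC)ccc1OC | intermediate
11 | (2E,6E)-8-(2,5-dimethoxyphenyl)-2,6-dimethylocta-2,6-dien-1-ol | OC/C(C)=C/CC/C(C)=C/Cc1cc(OC)ccc1OC | intermediate
12 | 2-[(2E,6E)-8-bromo-3,7-dimethylocta-2,6-dien-1-yl]-1,4-dimethoxybenzene | BrC/C(C)=C/CC/C(C)=C/Cc1cc(OC)ccc1OC | intermediate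
13 | lithium enolate of acetate 6 | CC1=CC(C)(C)CC[C@@H]1OC(=C)O[Li] | intermediate
14 | (1S)-2,4,4-trimethylcyclohex-2-en-1-yl (4E,8E)-10-(2,5-dimethoxyphenyl)-4,8-dimethyldeca-4,8-dienoate | CC1=CC(C)(C)CC[C@@H]1OC(=O)CC/C(C)=C/CC/C(C)=C/Cc1cc(OC)ccc1OC | intermediate
15 | tert-butyldimethylsilyl ketene acetal of 14 (ketene acetal geometry of no consequence) | CC1=CC(C)(C)CC[C@@H]1OC(O[Si](C)(C)C(C)(C)C)=CC/C(C)=C/CC/C(C)=C/Cc1cc(OC)ccc1OC | intermediate
16 | tert-butyldimethylsilyl ester of acid 17 (C2 epimers) | CC1=CCCC(C)(C)[C@H]1C(C(=O)O[Si](C)(C)C(C)(C)C)C/C(C)=C/CC/C(C)=C/Cc1cc(OC)ccc1OC | intermediate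
17 | (4E,8E)-10-(2,5-dimethoxyphenyl)-4,8-dimethyl-2-[(1R)-2,6,6-trimethylcyclohex-2-en-1-yl]deca-4,8-dienoic acid (C2 epimers) | CC1=CCCC(C)(C)[C@H]1C(C(=O)O)C/C(C)=C/CC/C(C)=C/Cc1cc(OC)ccc1OC | intermediate
18 | 2-thioxopyridin-1(2H)-yl ester of acid 17 (Barton ester, C2 epimers) | CC1=CCCC(C)(C)[C@H]1C(C(=O)On1ccccc1=S)C/C(C)=C/CC/C(C)=C/Cc1cc(OC)ccc1OC | intermediate
19 | 2-{(2E,6E)-3,7-dimethyl-9-[(1R)-2,6,6-trimethylcyclohex-2-en-1-yl]nona-2,6-dien-1-yl}-1,4-dimethoxybenzene | CC1=CCCC(C)(C)[C@H]1CC/C(C)=C/CC/C(C)=C/Cc1cc(OC)ccc1OC | intermediate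
20 | 2-{(2E,6E)-3,7-dimethyl-9-[(1R)-2,6,6-trimethylcyclohex-2-en-1-yl]nona-2,6-dien-1-yl}cyclohexa-2,5-diene-1,4-dione | CC1=CCCC(C)(C)[C@H]1CC/C(C)=C/CC/C(C)=C/CC1=CC(=O)C=CC1=O | target

Total step count: 10.
Longest linear sequence: 7 steps. This holds for steps 4–10 from 7 and 8, and equally for steps 1–3 followed by 7–10 from 1 and 2.

Steps most likely to fail

Step 8. The substituted ketene acetal carbon must bond next to C6'(CH3)2. Steric compression against the pseudoaxial methyl may slow the shift so far that C-silylation, desilylation or thermal elimination of the allylic ester takes over.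
The fallback sets out from 5 and 12 and comes back at 19. It replaces the ester-tethered union by a one-carbon [2,3]-shift followed by sulfone coupling.
- Alcohol 5 is O-alkylated (KH, Bu3SnCH2I, THF) to tributyl({[(1S)-2,4,4-trimethylcyclohex-2-en-1-yl]oxy}methyl)stannane F1.
- Tin–lithium exchange (n-BuLi, THF, −78 °C) triggers a Wittig–Still [2,3]-rearrangement. Its five-membered, equally suprafacial transition state brings only a CH2 to C1' and should give (R)-α-cyclogeraniol F2.
- Treatment with PhSSPh and Bu3P gives {[(1R)-2,6,6-trimethylcyclohex-2-en-1-yl]methyl}(phenyl)sulfane F3.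
- Oxidation with H2O2 and catalytic ammonium molybdate gives the α-cyclogeranyl phenyl sulfone F4.
- Lithiation (n-BuLi, THF, −78 °C) and alkylation with 12 gives the Cα-phenylsulfonyl derivative of 19 F5.
- Reductive desulfonylation (Na/Hg, Na2HPO4, MeOH) gives 19.

Step 7. Proton transfer between the acetate enolate and the product ester may lead to double alkylation, and Claisen self-condensation of the acetate may compete.
The fallback sets out from 12 and 5 and comes back at 14. Compounds 6 and 13 are then not needed.
- Bromide 12 is alkylated with dilithioacetate (AcOH, 2 LDA, THF–DMPU, 0 °C), a dianion that cannot self-condense. This gives (4E,8E)-10-(2,5-dimethoxyphenyl)-4,8-dimethyldeca-4,8-dienoic acid F6.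
- F6 is joined to 5 by Steglich esterification (DCC, DMAP, CH2Cl2), so the two halves meet at oxygen and step 8 alone forges the carbon link to the ring.

Step 5. Site selectivity may be poor between the two trisubstituted olefins, since the internal one is not deactivated and its ArCH2 is doubly activated. Over-oxidation is also possible.
The fallback sets out from 9 (made from 7 as in step 4) and comes back at 11. It oxidises before the arene is attached.
- Commercial geranyl acetate F7, whose acetoxy group deactivates the 2,3-olefin, is hydroxylated (SeO2 cat., t-BuOOH) to (2E,6E)-8-hydroxy-3,7-dimethylocta-2,6-dien-1-yl acetate F8.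
- Silylation (TBSCl, imidazole, DMF) gives the TBS ether F9.
- Aryllithium 9 is transmetallated (MgBr2·OEt2) and, under Li2CuCl4 catalysis, displaces the allylic acetate at the primary terminus. This gives the TBS ether of 11 F10.
- TBAF in THF releases 11.

Further compounds
F1 | step 8 | tributyl({[(1S)-2,4,4-trimethylcyclohex-2-en-1-yl]oxy}methyl)stannane | CC1=CC(C)(C)CC[C@@H]1OC[Sn](CCCC)(CCCC)CCCC
F2 | step 8 | [(1R)-2,6,6-trimethylcyclohex-2-en-1-yl]methanol, (R)-α-cyclogeraniol | CC1=CCCC(C)(C)[C@H]1CO
F3 | step 8 | {[(1R)-2,6,6-trimethylcyclohex-2-en-1-yl]methyl}(phenyl)sulfane | CC1=CCCC(C)(C)[C@H]1CSc1ccccc1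
F4 | step 8 | ({[(1R)-2,6,6-trimethylcyclohex-2-en-1-yl]methyl}sulfonyl)benzene | CC1=CCCC(C)(C)[C@H]1CS(=O)(=O)c1ccccc1
F5 | step 8 | 2-{(2E,6E)-3,7-dimethyl-9-(phenylsulfonyl)-9-[(1R)-2,6,6-trimethylcyclohex-2-en-1-yl]nona-2,6-dien-1-yl}-1,4-dimethoxybenzene (C9 epimers) | CC1=CCCC(C)(C)[C@H]1C(S(=O)(=O)c1ccccc1)C/C(C)=C/CC/C(C)=C/Cc1cc(OC)ccc1OC
F6 | step 7 | (4E,8E)-10-(2,5-dimethoxyphenyl)-4,8-dimethyldeca-4,8-dienoic acid | OC(=O)CC/C(C)=C/CC/C(C)=C/Cc1cc(OC)ccc1OC
F7 | step 5 | geranyl acetate (commercial) | CC(C)=CCC/C(C)=C/COC(C)=O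
F8 | step 5 | (2E,6E)-8-hydroxy-3,7-dimethylocta-2,6-dien-1-yl acetate | OC/C(C)=C/CC/C(C)=C/COC(C)=O
F9 | step 5 | (2E,6E)-8-[(tert-butyldimethylsilyl)oxy]-3,7-dimethylocta-2,6-dien-1-yl acetate | CC(C)(C)[Si](C)(C)OC/C(C)=C/CC/C(C)=C/COC(C)=O
F10 | step 5 | tert-butyl{[(2E,6E)-8-(2,5-dimethoxyphenyl)-2,6-dimethylocta-2,6-dien-1-yl]oxy}dimethylsilane | CC(C)(C)[Si](C)(C)OC/C(C)=C/CC/C(C)=C/Cc1cc(OC)ccc1OC
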